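The data stem from a simulated flask with constants of no real substance; noise was put on by code.

The mono adduct of the autumn run reads 31 % at 8.00 min and falls from then on, so the first addition, which costs one reagent per starting material, is taken here as finished by then, and the remaining share of the charge, f = 69.0 %, is taken to be the unseen other mono adduct.

| flask | starting material | reagent | remark | time |
|---|---|---|---|---|
| dusk | 0.067 M | 0.10 M | run made earlier |  |
| autumn | 0.050 M | 0.10 M | run made earlier |  |
| north-west | 0.10 M | 0.100 M |  | 5.0 h |
| west | 0.10 M | 0.250 M |  | 5.0 h |
| north | 0.10 M | 0.300 M |  | 5.0 h |

- dusk (time / min: double product / %, mono adduct / %): 8.00: 0, 27; 20.0: 2, 25; 40.0: 3, 16; 60.0: 5, 10; 80.0: 5, 6; 120: 10, 5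
- autumn (time / min: double product / %, mono adduct / %): 8.00: 0, 31; 15.0: 0, 29; 25.0: 2, 23; 40.0: 6, 19; 60.0: 9, 13; 120: 11, 3

(readings scatter by 1.5 percentage points)

- steps that have been proposed: mono adduct + by-product -> side product; reagent <-> dormant form; starting material + reagent -> other mono adduct + by-product; starting material + reagent -> mono adduct + by-product; reagent + mono adduct -> double product + by-product; reagent + other mono adduct -> double product + by-product

* final double product, as a percentage of the starting material charged, for each flask in turn (north-west, west, north)

The proposed steps let either mono adduct take a second reagent. What a flask offers that second addition is its surplus S, the reagent charge minus the starting material charge: 0.0500 M in autumn, 0 M in north-west, 0.150 M in west and 0.200 M in north.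

With a pool of other mono adduct P = f·(starting material charge), x the double product formed by time t and k_D the rate constant of the second addition, dx/dt = k_D(P−x)(S−x) integrates to ln[(S−x)P/(S(P−x))] = (S−P)k_D t. The autumn reading of 11 % at 120 min, which carries its scatter, then gives the second-addition constant k_D = 0.0307 L mol⁻¹ min⁻¹.

Holding S constant, the pseudo-first-order shortcut, gives west 51.7 %. But each double product consumes surplus, so S falls during the run, and the full form gives 46.4 % for west, less than the shortcut, 53.9 % for north, and, with S at zero, zero for north-west.

One objection stands: between 8.00 min and 120 min autumn's mono adduct loses 28 percentage points while double product gains 11 points, so the mono adduct could be a source, and the reckoning above does not exclude that. This reckoning still commits to the pool f, larger than the mono adduct reading.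

The forecast gives 1.5 %, 14 % and 16 % for north-west, west and north, on the ground “I take mono adduct as its source”; for west, this reckoning stands higher.

North-west, west and north give 2.09 %, 44.8 % and 53.2 %.

    mono adduct + by-product → side product (k = 0.00620 L mol⁻¹ s⁻¹)
    reagent ⇌ dormant form (K = 0.240, k = 0.00900 s⁻¹)
    starting material + reagent → other mono adduct + by-product (k = 0.0440 L mol⁻¹ s⁻¹)
    starting material + reagent → mono adduct + by-product (k = 0.0270 L mol⁻¹ s⁻¹)
    reagent + mono adduct → double product + by-product (k = 0.00100 L mol⁻¹ s⁻¹)
    reagent + other mono adduct → double product + by-product (k = 5.50 × 10⁻⁴ L mol⁻¹ s⁻¹)

At 5.00 h the west flask holds 23.7 % of other mono adduct beside 44.8 % of double product, together 68.5 % of the charge. Carried to 2.50 h, k_D reckons 31.5 % for west and 38.5 % for north, and the flasks then hold 31.6 % in west and 39.1 % in north.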